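Summed over the readings of both earlier runs, left-handed product stood at 107 % against 54.1 % for right-handed product, about twice as much. That sum mixes in readings taken after left-handed substrate had thinned, so it is no rate ratio at equal substrate. I therefore counted each product as what its own hand had lost and took the ratio of the logarithms of the fractions of each hand left over. The last east reading gave s = 1.98, and the last north-east reading gave 1.95. I kept the east reading of s as the selectivity factor: the rate of the left hand over the rate of the right hand at equal substrate. Products made in that ratio have an excess E of 32.9 %.

| flask | left-handed substrate | right-handed substrate | reagent | remark | time |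
|---|---|---|---|---|---|
| north-east | 20 mM | 20 mM | 2.4 equiv | run made earlier |  |
| east | 20 mM | 20 mM | 5.2 equiv | run made earlier |  |
| violet | 20 mM | 20 mM | 2.00 equiv |  | 6.0 min |
| green | 20 mM | 20 mM | 2.50 equiv |  | 6.0 min |
| red | 20 mM | 20 mM | 4.00 equiv |  | 6.0 min |

| run | time / min | left-handed product / % | right-handed product / % |
|---|---|---|---|
| north-east | 0.500 | 2.7 | 0.1 |
| north-east | 0.833 | 3.9 | 2.5 |
| north-east | 1.50 | 6.4 | 3.8 |
| north-east | 3.00 | 8.9 | 2.9 |
| north-east | 6.00 | 14.6 | 8.1 |
| east | 0.500 | 4.6 | 0.9 |
| east | 0.833 | 6.4 | 4.1 |
| east | 1.50 | 11.4 | 4.0 |
| east | 3.00 | 18.0 | 9.1 |
| east | 6.00 | 30.1 | 18.6 |

(readings scatter by 1 percentage point)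

- reagent is single-handed; left-handed substrate and right-handed substrate are mirror images of each other, charged as a racemate, each of them at the stated concentration
- the analysis behind the earlier runs scatters by 1 percentage point, standard deviation
- an excess is the difference of the two amounts in percent of their sum
- "hardly changes" means that all values lie within two and a half points (for a concentration: within two and a half percent of the largest)
- the handed part of reagent does not stay in what it makes, so the products of the two hands are mirror images too

- excess of left-handed product over right-handed product at the end for violet, green, red, in this order
- the course of these numbers from the first flask to the last (hardly changes / falls all the way / rises all the way / rises, then falls / falls, then rises)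

I looked for the concentration that set the pace, and it was the reagent's. From north-east to east the reagent charge rose 2.17 times, and total product at 6.00 min rose 2.15 times. North-east held 2.4 equiv, more than the two substrates together, and its products reached 22.7 % of them. So I treated each hand as pseudo-first-order, with reagent changing the pace and not the split.

Then I ran the flasks in my head. In the first instants the substrates were equal, so product formed at excess E. In the middle, left-handed substrate thinned faster, and new product came in the ratio s times left-handed over right-handed substrate. By the end the excess had to lie below E, and further below in red, with twice the reagent of violet. The last readings showed this direction, 28.6 % in north-east and 23.6 % in east, though each reading scattered by 1 percentage point.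

The forecast gave 31 %, 30 % and 27 %, so falls all the way: the excess “erodes as the fast hand runs out”. Its start was near 35 %, mine 32.9 %.

The flasks gave 31.5 %, 30.9 % and 29.2 %: hardly changes.

    reagent + left-handed substrate → left-handed product (k = 0.0278 M⁻¹ s⁻¹)
    reagent + right-handed substrate → right-handed product (k = 0.0128 M⁻¹ s⁻¹)
    left-handed substrate ⇌ achiral form (K = 0.0479, k = 0.00491 s⁻¹)
    right-handed substrate ⇌ achiral form (K = 0.0479, k = 0.00491 s⁻¹)
    achiral form → waste (k = 0.00510 s⁻¹)
    achiral form → side product (k = 0.00438 s⁻¹)
    left-handed product ⇌ right-handed product (k = 2.30 × 10⁻⁴ s⁻¹)

Violet ended 1.4 points below my E and red 3.7 points below it. At 2.54 min in violet, right-handed substrate went to right-handed product at 0.093 of the rate at which it went to achiral form, forward step alone, and achiral form fell back 22 times faster than it went on. Red kept 50 % of its left-handed substrate and 60 % of its right-handed substrate at 6.00 min, so my rule put new product there at a ratio of 1.65.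

The numbers in the tables were computed for an exercise; scatter was added.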